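Cuts: the two N–H bonds are masked as N–SO2Ph. The cyclohexene C3=C4 alkene is then cut (metathesis of a vinyl and an isopropenyl group), then the C1–C2 ring bond between quaternary carbon and aryl methine ([3,3] shift), then the ester C–O bond tethering the two indole halves.
Enabling feature: in the cyclohexene, quaternary C1 (CH3, (E)-2-(indol-5-yl)ethenyl) is bonded to methine C2 (indol-5-yl). C3, the alkene CH on C2, can be traced back to a carboxyl carbon, so the exocyclic styryl C=C lies γ,δ to C3, which is the pattern left by an ester-enolate Claisen rearrangement.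
Forward order: both indole rings are bought intact (5-bromoindole-3-acetic acid), and one common bromide is divided into a 5-carbaldehyde and a 5-acetic acid. The aldehyde grows into a (Z)-allylic alcohol, esterification joins the halves through oxygen, the rearrangement joins them through carbon, and the cyclohexene, the only ring built, closes afterwards.
Stereochemistry: a CBS reduction sets one carbinol centre, and trans-hydroalumination/iodination plus a stereoretentive Suzuki coupling set the (Z)-alkene. The chair [3,3] array converts carbinol configuration, alkene geometry and ketene acetal geometry into (1S), (2R) and the (E)-styryl alkene, and later steps avoid epimerising conditions.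

Key step: step 15

Abbreviation: Ar = 3-(2-methylbut-3-en-2-yl)-1-(phenylsulfonyl)-1H-indol-5-yl.
Remark on the chemistry (assumption): in the CBS step the indolyl group is taken as the large flank and the linear propynyl group as the small one. The descriptor change from (S) in 13 to (R) in 15 is a CIP ranking effect, not an inversion.

Step 1
Reactants: 1 5-bromoindole-3-acetic acid
Product: 2 methyl 2-(5-bromo-1H-indol-3-yl)acetate
Conditions: MeOH, H2SO4 (cat.), reflux
Reagents that add atoms: methanol, CO
Why: Fischer esterification of an unhindered arylacetic acid gives the enolisable ester needed for the gem-dimethylation.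

Step 2
Reactants: 2 methyl 2-(5-bromo-1H-indol-3-yl)acetate
Product: 3 methyl 2-[5-bromo-1-(phenylsulfonyl)-1H-indol-3-yl]acetate
Conditions: NaH, THF/DMF, 0 °C; PhSO2Cl, 0 °C → rt
Reagents that add atoms: benzenesulfonyl chloride, O=S(=O)(Cl)c1ccccc1
Why: N-sulfonylation of the indolyl anion (N–H is the most acidic site) installs an electron-withdrawing group that protects nitrogen, deactivates C2=C3 and later restrains benzylic ionisation.

Step 3
Reactants: 3 methyl 2-[5-bromo-1-(phenylsulfonyl)-1H-indol-3-yl]acetate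
Product: 5 methyl 2-[5-bromo-1-(phenylsulfonyl)-1H-indol-3-yl]-2-methylpropanoate, via monomethyl ester 4 (not isolated)
Conditions: NaH (excess), MeI (excess), DMF, 0 °C → rt
Reagents that add atoms: iodomethane, CI
Why: Exhaustive enolate alkylation (two SN2 methylations of the acidic heteroarylacetate) stops cleanly at the quaternary carbon because no α-hydrogen remains.

Step 4
Reactants: 5 methyl 2-[5-bromo-1-(phenylsulfonyl)-1H-indol-3-yl]-2-methylpropanoate
Product: 6 2-[5-bromo-1-(phenylsulfonyl)-1H-indol-3-yl]-2-methylpropanal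
Conditions: DIBAL-H, CH2Cl2, −78 °C; aq. Rochelle salt
Reagents that add atoms: none
Why: In this partial DIBAL-H reduction the aluminium hemiacetal next to the quaternary carbon persists at −78 °C and releases the non-enolisable aldehyde only on work-up.

Step 5
Reactants: 6 2-[5-bromo-1-(phenylsulfonyl)-1H-indol-3-yl]-2-methylpropanal
Product: 7 5-bromo-3-(2-methylbut-3-en-2-yl)-1-(phenylsulfonyl)-1H-indole (Ar–Br)
Conditions: Ph3PCH3Br, KHMDS, THF, 0 °C; then 6, 0 °C → rt
Reagents that add atoms: methyltriphenylphosphonium bromide, C[P+](c1ccccc1)(c1ccccc1)c1ccccc1.[Br-]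
Why: Wittig methylenation works well here because the small ylide reaches the neopentyl-type carbonyl and the aldehyde cannot enolise.

Step 6
Reactants: 7 5-bromo-3-(2-methylbut-3-en-2-yl)-1-(phenylsulfonyl)-1H-indole
Product: 9 3-(2-methylbut-3-en-2-yl)-1-(phenylsulfonyl)-1H-indole-5-carbaldehyde (Ar–CHO), via 5-lithioindole 8 (not isolated)
Conditions: t-BuLi (2 equiv), THF, −95 °C; DMF, −95 → −40 °C; then H2O
Reagents that add atoms: N,N-dimethylformamide, CN(C)C=O
Why: Bromine–lithium exchange with t-BuLi at very low temperature outruns sulfonyl-directed C2 deprotonation (further hindered by the flanking tertiary alkyl group), and a cold DMF quench formylates C5 before the aryllithium can equilibrate.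

Step 7
Reactants: 9 Ar–CHO; 10 1-propynylmagnesium bromide
Product: 11 rac-1-Ar-but-2-yn-1-ol
Conditions: THF, −78 → 0 °C; then H2O
Reagents that add atoms: none
Why: 1,2-addition of an alkynyl Grignard reagent to an aryl aldehyde is reliable, and the racemic centre is erased in the next step.

Step 8
Reactants: 11 rac-1-Ar-but-2-yn-1-ol
Product: 12 1-Ar-but-2-yn-1-one
Conditions: Dess–Martin periodinane, CH2Cl2, 0 °C → rt
Reagents that add atoms: none
Why: Dess–Martin oxidation of the activated benzylic propargylic alcohol proceeds under neutral conditions that leave alkenes, alkyne and sulfonamide untouched.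

Step 9
Reactants: 12 1-Ar-but-2-yn-1-one
Product: 13 (S)-1-Ar-but-2-yn-1-ol
Conditions: (S)-Me-CBS (cat.), catecholborane, toluene, −78 °C; then H2O
Reagents that add atoms: none
Why: In the Corey–Bakshi–Shibata reduction the carbonyl oxygen binds the catalyst boron anti to the bulkier indolyl flank, so hydride goes to the Re face and sets the (S)-carbinol, while catecholborane at −78 °C does not hydroborate the alkyne or the alkene.

Step 10
Reactants: 13 (S)-1-Ar-but-2-yn-1-ol
Product: 15 (R,Z)-3-iodo-1-Ar-but-2-en-1-ol, via cyclic alkenylalanate 14 (not isolated)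
Conditions: Red-Al, THF, 0 °C → rt; I2, THF, −78 → 0 °C; aq. Rochelle salt
Reagents that add atoms: iodine, II
Why: Hydroxyl-directed trans-hydroalumination puts hydrogen on the proximal alkyne carbon and holds aluminium on the distal carbon in a five-membered ring (cis to the carbinol carbon), and iodinolysis with retention gives the (Z)-iodide with the carbinol centre unchanged.

Step 11
Reactants: 15 (R,Z)-3-iodo-1-Ar-but-2-en-1-ol; 16 isoprene
Product: 18 (R,Z)-3,6-dimethyl-1-Ar-hepta-2,6-dien-1-ol, via homoallylic borane 17 (not isolated)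
Conditions: disiamylborane (from BH3·THF + 2-methylbut-2-ene, THF, 0 °C), 16 (large excess), 0 °C → rt, excess 16 evaporated; then 15, PdCl2(dppf) (cat.), AsPh3 (cat.), aq. K3PO4, DMF, 50 °C
Reagents that add atoms: none
Why: This is a selective monohydroboration followed by a B-alkyl Suzuki–Miyaura coupling, in which the bulky dialkylborane (unlike 9-BBN) strongly prefers the monosubstituted over the 1,1-disubstituted alkene of a 2-alkylbutadiene and places boron on the terminal carbon, only the primary alkyl group transfers to palladium, and coupling at the alkenyl iodide occurs with retention so the new chain stays cis to the carbinol carbon.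

Step 12
Reactants: 7 Ar–Br
Product: 19 tert-butyl 2-Ar-acetate
Conditions: ClZnCH2CO2t-Bu, Pd(dba)2 (cat.), Q-Phos (cat.), THF, rt → 50 °C
Reagents that add atoms: (2-tert-butoxy-2-oxoethyl)zinc chloride, CC(C)(C)OC(=O)C[Zn]Cl
Why: Palladium-catalysed α-arylation of a zinc ester enolate (Reformatsky reagent, Negishi-type coupling) is mild and nearly neutral, so neither the sulfonamide nor the hindered vinyl group interferes.

Step 13
Reactants: 19 tert-butyl 2-Ar-acetate
Product: 20 2-Ar-acetic acid
Conditions: TFA/CH2Cl2, 0 °C → rt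
Reagents that add atoms: none
Why: Acidolysis of the tert-butyl ester (E1 loss of isobutene) avoids the hydroxide that would threaten N–SO2Ph, and the sulfonyl-deactivated indole and monosubstituted alkene are not protonated by TFA.

Step 14
Reactants: 20 2-Ar-acetic acid; 18 (R,Z)-3,6-dimethyl-1-Ar-hepta-2,6-dien-1-ol
Product: 21 (R,Z)-3,6-dimethyl-1-Ar-hepta-2,6-dien-1-yl 2-Ar-acetate
Conditions: DCC, DMAP (cat.), CH2Cl2, 0 °C → rt
Reagents that add atoms: none
Why: Steglich esterification acylates the alcohol oxygen without breaking the carbinol C–O bond, so configuration and alkene geometry are retained.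

Step 15
Reactants: 21 (R,Z)-3,6-dimethyl-1-Ar-hepta-2,6-dien-1-yl 2-Ar-acetate
Product: 24 (2R,3S)-2-Ar-3-[(E)-2-Ar-ethenyl]-3,6-dimethylhept-6-enoic acid, via silyl ketene acetal 22 (not isolated), via trimethylsilyl ester 23 (not isolated)
Conditions: LiHMDS, THF/DMPU, −78 °C; TMSCl, −78 °C → rt; then dil. aq. acid
Reagents that add atoms: none
Why: LiHMDS removes the acidic benzylic α-proton and TMSCl traps the enolate as the (Z)-silyl ketene acetal 22 (indolyl cis to OSiMe3), which undergoes a concerted suprafacial [3,3]-sigmatropic shift in which the α-carbon bonds to the methyl-bearing alkene terminus as the allylic C–O bond breaks, and silyl ester 23 is hydrolysed on work-up. The closest known reaction type is the Ireland–Claisen rearrangement of secondary allylic arylacetates with 1,3-chirality transfer onto a trisubstituted alkene. No ring is closed, the six-membered chair being only the transition-state array. The quaternary carbon is controlled by the (R)-carbinol centre and the (Z)-alkene: the carbinol indolyl group sits equatorial (axial would clash 1,3-diaxially with the axial homomethallyl chain), so one alkene face is attacked, giving (3S) and the (E)-styryl alkene. The methine is controlled by the ketene acetal geometry within the chair, which places its indolyl group equatorial and gives (2R), i.e. aryl and methyl cis in the later ring. The step needs one ketene acetal geometry, chair over boat and a concerted shift over ionisation, secured respectively by the aryl-biased enolisation in a dipolar medium, by the acyclic substrate with its equatorial anchor, and by the electron-withdrawing N-sulfonyl group para-related to the carbinol carbon.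

Step 16
Reactants: 24 (2R,3S)-2-Ar-3-[(E)-2-Ar-ethenyl]-3,6-dimethylhept-6-enoic acid
Product: 25 methyl (2R,3S)-2-Ar-3-[(E)-2-Ar-ethenyl]-3,6-dimethylhept-6-enoate
Conditions: TMSCHN2, toluene/MeOH, 0 °C → rt
Reagents that add atoms: (trimethylsilyl)diazomethane, C[Si](C)(C)C=[N+]=[N-]
Why: O-methylation of the carboxylic acid with a diazoalkane needs no base and attacks oxygen rather than the crowded carbonyl, so the α-aryl centre is not epimerised.

Step 17
Reactants: 25 methyl (2R,3S)-2-Ar-3-[(E)-2-Ar-ethenyl]-3,6-dimethylhept-6-enoate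
Product: 26 (2R,3S)-2-Ar-3-[(E)-2-Ar-ethenyl]-3,6-dimethylhept-6-en-1-ol
Conditions: DIBAL-H (excess), CH2Cl2, −78 → 0 °C; aq. Rochelle salt
Reagents that add atoms: none
Why: Full DIBAL-H reduction of the ester is non-basic, tolerates N-sulfonylindoles at low temperature and leaves both stereocentres alone.

Step 18
Reactants: 26 (2R,3S)-2-Ar-3-[(E)-2-Ar-ethenyl]-3,6-dimethylhept-6-en-1-ol
Product: 27 (2R,3S)-2-Ar-3-[(E)-2-Ar-ethenyl]-3,6-dimethylhept-6-enal
Conditions: Dess–Martin periodinane, CH2Cl2, 0 °C → rt
Reagents that add atoms: none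
Why: Dess–Martin oxidation uses no amine base, so the configurationally labile α-aryl aldehyde should be obtained without epimerisation and is used at once.

Step 19
Reactants: 27 (2R,3S)-2-Ar-3-[(E)-2-Ar-ethenyl]-3,6-dimethylhept-6-enal
Product: 28 (3R,4S)-3-Ar-4-[(E)-2-Ar-ethenyl]-4,7-dimethylocta-1,7-diene
Conditions: Tebbe reagent, pyridine (cat.), THF/toluene, −40 → 0 °C; then aq. NaOH
Reagents that add atoms: Tebbe reagent, C[Al](C)C[Ti](Cl)(C1C=CC=C1)C1C=CC=C1
Why: Tebbe methylenation proceeds through a non-basic titanium methylidene and an oxatitanacyclobutane, so the hindered enolisable aldehyde is olefinated at low temperature with the α-aryl centre intact.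

Step 20
Reactants: 28 (3R,4S)-3-Ar-4-[(E)-2-Ar-ethenyl]-4,7-dimethylocta-1,7-diene
Product: 29 bis-N-phenylsulfonyl cyclohexene, i.e. (1S,2R)-1,4-dimethyl-2-Ar-1-[(E)-2-Ar-ethenyl]cyclohex-3-ene
Conditions: Grubbs II (cat.), CH2Cl2 (high dilution), 40 °C
Reagents that add atoms: none
Why: In this ring-closing metathesis ruthenium loads on the only vinyl group whose allylic carbon is not quaternary and closes the six-membered ring onto the isopropenyl group with loss of ethene, while the two tert-allylic vinyl groups and the neopentyl-type styryl alkene are too hindered to compete and the modest temperature avoids a Cope shift of the 1,5-diene.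

Step 21
Reactants: 29 bis-N-phenylsulfonyl cyclohexene
Product: 30 5-[(E)-2-{(1S,2R)-1,4-dimethyl-2-[3-(2-methylbut-3-en-2-yl)-1H-indol-5-yl]cyclohex-3-en-1-yl}ethenyl]-3-(2-methylbut-3-en-2-yl)-1H-indole (target)
Conditions: KOH, THF/MeOH/H2O, 60 °C
Reagents that add atoms: none
Why: Nucleophilic cleavage of the N–S bonds (hydrolysis of N-sulfonylindoles, with the indolyl anion as leaving group) frees both N–H groups under conditions that affect neither the alkenes nor the non-acidic stereocentres.

Compound list
1 | 5-bromoindole-3-acetic acid | OC(=O)Cc1c[nH]c2ccc(Br)cc12 | starting material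
2 | methyl 2-(5-bromo-1H-indol-3-yl)acetate | COC(=O)Cc1c[nH]c2ccc(Br)cc12 | intermediate
3 | methyl 2-[5-bromo-1-(phenylsulfonyl)-1H-indol-3-yl]acetate | COC(=O)Cc1cn(S(=O)(=O)c3ccccc3)c2ccc(Br)cc12 | intermediate
4 | methyl 2-[5-bromo-1-(phenylsulfonyl)-1H-indol-3-yl]propanoate (racemic, not isolated) | COC(=O)C(C)c1cn(S(=O)(=O)c3ccccc3)c2ccc(Br)cc12 | intermediate
5 | methyl 2-[5-bromo-1-(phenylsulfonyl)-1H-indol-3-yl]-2-methylpropanoate | COC(=O)C(C)(C)c1cn(S(=O)(=O)c3ccccc3)c2ccc(Br)cc12 | intermediate
6 | 2-[5-bromo-1-(phenylsulfonyl)-1H-indol-3-yl]-2-methylpropanal | O=CC(C)(C)c1cn(S(=O)(=O)c3ccccc3)c2ccc(Br)cc12 | intermediate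
7 | 5-bromo-3-(2-methylbut-3-en-2-yl)-1-(phenylsulfonyl)-1H-indole | C=CC(C)(C)c1cn(S(=O)(=O)c3ccccc3)c2ccc(Br)cc12 | intermediate
8 | 5-lithio-3-(2-methylbut-3-en-2-yl)-1-(phenylsulfonyl)-1H-indole (not isolated) | C=CC(C)(C)c1cn(S(=O)(=O)c3ccccc3)c2ccc([Li])cc12 | intermediate
9 | 3-(2-methylbut-3-en-2-yl)-1-(phenylsulfonyl)-1H-indole-5-carbaldehyde | C=CC(C)(C)c1cn(S(=O)(=O)c3ccccc3)c2ccc(C=O)cc12 | intermediate
10 | 1-propynylmagnesium bromide | CC#C[Mg]Br | starting material
11 | rac-1-Ar-but-2-yn-1-ol | OC(C#CC)c1ccc2c(c1)c(C(C)(C)C=C)cn2S(=O)(=O)c1ccccc1 | intermediate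
12 | 1-Ar-but-2-yn-1-one | O=C(C#CC)c1ccc2c(c1)c(C(C)(C)C=C)cn2S(=O)(=O)c1ccccc1 | intermediate
13 | (S)-1-Ar-but-2-yn-1-ol | O[C@H](C#CC)c1ccc2c(c1)c(C(C)(C)C=C)cn2S(=O)(=O)c1ccccc1 | intermediate
14 | sodium cyclic alkoxy(alkenyl)bis(2-methoxyethoxy)alanate (not isolated) | CC1=C[C@H](c2ccc3c(c2)c(C(C)(C)C=C)cn3S(=O)(=O)c2ccccc2)O[Al-]1(OCCOC)OCCOC.[Na+] | intermediate
15 | (R,Z)-3-iodo-1-Ar-but-2-en-1-ol | O[C@H](/C=C(\I)C)c1ccc2c(c1)c(C(C)(C)C=C)cn2S(=O)(=O)c1ccccc1 | intermediate
16 | isoprene | C=CC(C)=C | starting material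
17 | bis(3-methylbutan-2-yl)(3-methylbut-3-en-1-yl)borane (not isolated) | C=C(C)CCB(C(C)C(C)C)C(C)C(C)C | intermediate
18 | (R,Z)-3,6-dimethyl-1-Ar-hepta-2,6-dien-1-ol | O[C@H](/C=C(/C)CCC(C)=C)c1ccc2c(c1)c(C(C)(C)C=C)cn2S(=O)(=O)c1ccccc1 | intermediate
19 | tert-butyl 2-Ar-acetate | CC(C)(C)OC(=O)Cc1ccc2c(c1)c(C(C)(C)C=C)cn2S(=O)(=O)c1ccccc1 | intermediate
20 | 2-Ar-acetic acid | C=CC(C)(C)c1cn(S(=O)(=O)c3ccccc3)c2ccc(CC(=O)O)cc12 | intermediate
21 | (R,Z)-3,6-dimethyl-1-Ar-hepta-2,6-dien-1-yl 2-Ar-acetate | C=CC(C)(C)c1cn(S(=O)(=O)c3ccccc3)c2ccc(CC(=O)O[C@H](/C=C(/C)CCC(C)=C)c3ccc4c(c3)c(C(C)(C)C=C)cn4S(=O)(=O)c3ccccc3)cc12 | intermediate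
22 | (Z)-O-trimethylsilyl ketene acetal of 21, Ar cis to OSiMe3 (not isolated) | C=CC(C)(C)c1cn(S(=O)(=O)c3ccccc3)c2ccc(/C=C(\O[Si](C)(C)C)O[C@H](/C=C(/C)CCC(C)=C)c3ccc4c(c3)c(C(C)(C)C=C)cn4S(=O)(=O)c3ccccc3)cc12 | intermediate
23 | trimethylsilyl ester of 24 (not isolated) | C=CC(C)(C)c1cn(S(=O)(=O)c3ccccc3)c2ccc(/C=C/[C@]([C@@H](C(=O)O[Si](C)(C)C)c3ccc4c(c3)c(C(C)(C)C=C)cn4S(=O)(=O)c3ccccc3)(C)CCC(C)=C)cc12 | intermediate
24 | (2R,3S)-2-Ar-3-[(E)-2-Ar-ethenyl]-3,6-dimethylhept-6-enoic acid | C=CC(C)(C)c1cn(S(=O)(=O)c3ccccc3)c2ccc(/C=C/[C@]([C@@H](C(=O)O)c3ccc4c(c3)c(C(C)(C)C=C)cn4S(=O)(=O)c3ccccc3)(C)CCC(C)=C)cc12 | intermediate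
25 | methyl (2R,3S)-2-Ar-3-[(E)-2-Ar-ethenyl]-3,6-dimethylhept-6-enoate | C=CC(C)(C)c1cn(S(=O)(=O)c3ccccc3)c2ccc(/C=C/[C@]([C@@H](C(=O)OC)c3ccc4c(c3)c(C(C)(C)C=C)cn4S(=O)(=O)c3ccccc3)(C)CCC(C)=C)cc12 | intermediate
26 | (2R,3S)-2-Ar-3-[(E)-2-Ar-ethenyl]-3,6-dimethylhept-6-en-1-ol | C=CC(C)(C)c1cn(S(=O)(=O)c3ccccc3)c2ccc(/C=C/[C@]([C@@H](CO)c3ccc4c(c3)c(C(C)(C)C=C)cn4S(=O)(=O)c3ccccc3)(C)CCC(C)=C)cc12 | intermediate
27 | (2R,3S)-2-Ar-3-[(E)-2-Ar-ethenyl]-3,6-dimethylhept-6-enal | C=CC(C)(C)c1cn(S(=O)(=O)c3ccccc3)c2ccc(/C=C/[C@]([C@@H](C=O)c3ccc4c(c3)c(C(C)(C)C=C)cn4S(=O)(=O)c3ccccc3)(C)CCC(C)=C)cc12 | intermediate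
28 | (3R,4S)-3-Ar-4-[(E)-2-Ar-ethenyl]-4,7-dimethylocta-1,7-diene | C=CC(C)(C)c1cn(S(=O)(=O)c3ccccc3)c2ccc(/C=C/[C@]([C@@H](C=C)c3ccc4c(c3)c(C(C)(C)C=C)cn4S(=O)(=O)c3ccccc3)(C)CCC(C)=C)cc12 | intermediate
29 | (1S,2R)-1,4-dimethyl-2-Ar-1-[(E)-2-Ar-ethenyl]cyclohex-3-ene | C=CC(C)(C)c1cn(S(=O)(=O)c3ccccc3)c2ccc(/C=C/[C@]3(C)CCC(C)=C[C@H]3c3ccc4c(c3)c(C(C)(C)C=C)cn4S(=O)(=O)c3ccccc3)cc12 | intermediate
30 | 5-[(E)-2-{(1S,2R)-1,4-dimethyl-2-[3-(2-methylbut-3-en-2-yl)-1H-indol-5-yl]cyclohex-3-en-1-yl}ethenyl]-3-(2-methylbut-3-en-2-yl)-1H-indole | C=CC(C)(C)c1c[nH]c2ccc(/C=C/[C@]3(C)CCC(C)=C[C@H]3c3ccc4[nH]cc(C(C)(C)C=C)c4c3)cc12 | target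

Total step count: 21 steps.
Longest linear sequence: 19 steps (steps 1–11, then 14–21). Steps 12 and 13 form the short branch from 7.

Steps most likely to fail

Step 15 (Ireland–Claisen rearrangement).
- Three processes could erode the relay of configuration to the methine and the quaternary carbon. These are leakage in the ketene acetal geometry during enolisation, heterolysis of the doubly activated C–O bond in competition with the concerted shift, and slow bond formation at the fully substituted alkene terminus.
- The fallback sets out from 9 and 18 and comes back at 27. It takes the geometry of the oxygen-bearing alkene from a stereodefined alkenyl halide instead of from an enolisation.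
- Takai olefination of 9 (CHI3, CrCl2, THF, 0 °C) should give (E)-5-(2-iodoethenyl)-3-(2-methylbut-3-en-2-yl)-1-(phenylsulfonyl)-1H-indole F1.
- Copper-catalysed C–O coupling of F1 with 18 (CuI, 3,4,7,8-tetramethylphenanthroline, Cs2CO3, toluene) proceeds with retention to the (E)-configured allyl vinyl ether F2.
- On heating in the same flask, F2 undergoes the aliphatic Claisen rearrangement through the same chair. It forms the same C–C bond and both stereocentres and delivers aldehyde 27 directly, so the acid branch and steps 14–18 are no longer needed.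

Step 9 (CBS reduction).
- Both ketone flanks are unsaturated. Insufficient discrimination between them, or uncatalysed background reduction of the electrophilic ynone, would lower the enantiomeric purity, and the chirality transfer would then pass that loss on unchanged to the target.
- The fallback sets out from 9 and comes back at 13. It creates the stereocentre in the C–C bond-forming event rather than in a reduction.
- It uses catalytic enantioselective alkynylation of the aldehyde with propyne (Me2Zn, dinuclear zinc–ProPhenol catalyst, toluene). The ligand antipode is chosen to deliver the alkynyl group to the Re face of the aldehyde.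
- This detour makes no new compound (F0) and also removes steps 7 and 8.

Step 11 (diene monohydroboration and B-alkyl Suzuki coupling).
- Incomplete site selectivity or double hydroboration of the diene could occur. Slow transmetalation from the hindered trialkylborane could also let protodeiodination or isomerisation of the alkenyl iodide compete.
- The fallback sets out from 15 and comes back at 18. It replaces the hydroboration by a preformed homoallyl metal.
- Zinc insertion into commercial 4-bromo-2-methylbut-1-ene (Zn, LiCl, THF) gives (3-methylbut-3-en-1-yl)zinc bromide F3.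
- F3 is used in excess and coupled with 15 in a Negishi coupling (Pd(OAc)2, SPhos, THF, rt). This coupling tolerates the free hydroxyl group and proceeds with retention of the (Z)-geometry.

Further compounds
F1 | step 15 | (E)-5-(2-iodoethenyl)-3-(2-methylbut-3-en-2-yl)-1-(phenylsulfonyl)-1H-indole | C=CC(C)(C)c1cn(S(=O)(=O)c3ccccc3)c2ccc(/C=C/I)cc12
F2 | step 15 | (E)-2-Ar-ethenyl (R,Z)-3,6-dimethyl-1-Ar-hepta-2,6-dien-1-yl ether (allyl vinyl ether) | C=CC(C)(C)c1cn(S(=O)(=O)c3ccccc3)c2ccc(/C=C/O[C@H](/C=C(/C)CCC(C)=C)c3ccc4c(c3)c(C(C)(C)C=C)cn4S(=O)(=O)c3ccccc3)cc12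
F0 | step 9 | none | none
F3 | step 11 | (3-methylbut-3-en-1-yl)zinc bromide | C=C(C)CC[Zn]Br
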